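**Assumptions:** (13Z)-octadec-13-enal, a pheromone aldehyde sold in bulk, is taken as a cheap commercial starting material; the ligand antipode named in step 2 is taken to give the (R)-boronate, which is from memory and must be confirmed on 8 by Mosher analysis (the mirror-image ligand is equally available).

The target read from the SMILES is (2R)-2-[(12Z)-heptadec-12-en-1-yl]-5,8-dihydroxychroman-4-one.

## Retrosynthetic overview

1. 10 ⇒ 9: break the aryl C8a–O1 bond; ring B closes by intramolecular oxa-Michael addition of the (R)-carbinol to an acylquinone, which also delivers the 5,8-hydroquinone.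
2. 9 ⇒ 8: the acylquinone comes from oxidative demethylation of a 2,5-dimethoxyphenyl ketone in the same flask.
3. 8 ⇒ 6: the carbinol C–O bond comes from enantioselective β-borylation/oxidation of an (E)-enone, which sets the only stereocentre.
4. 6 ⇒ 1 + 2: aldol condensation; the (Z)-alkene is bought with aldehyde 2.
5. Ring order: ring A (benzene) is bought in 1; ring B (pyranone) is the only ring made, in the last step.

## Route

Step 1
Reactants: 1 1-(2,5-dimethoxyphenyl)ethan-1-one; 2 (13Z)-octadec-13-enal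
Product: 6 (2E,15Z)-1-(2,5-dimethoxyphenyl)icosa-2,15-dien-1-one, via lithium enolate 3 (not isolated), via lithium aldolate 4 (not isolated), via mesylate 5 (not isolated)
Conditions: LiN(SiMe3)2 (1.05 equiv), THF, –78 °C; 2 (1.0 equiv), –78 °C; MsCl (1.3 equiv), –78 → 0 °C; DBU (2.5 equiv), 0 → 23 °C
Reagents that add atoms: none
Why: Directed aldol addition of the preformed lithium enolate 3 to the enolisable aldehyde avoids aldehyde self-condensation, and mesylation of aldolate 4 followed by DBU-mediated E1cB elimination of 5 gives the conjugated (E)-enone under thermodynamic control (aldol condensation by mesylate elimination); the isolated (Z)-alkene is inert and no stereocentre is carried on.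

Step 2
Reactants: 6 (2E,15Z)-1-(2,5-dimethoxyphenyl)icosa-2,15-dien-1-one
Product: 8 (3R,15Z)-1-(2,5-dimethoxyphenyl)-3-hydroxyicos-15-en-1-one, via boronate 7 (not isolated)
Conditions: CuCl (3 mol%), NaOtBu (6 mol%), (R)-1-[(S)-2-(diphenylphosphino)ferrocenyl]ethyldicyclohexylphosphine (3 mol%), B2pin2 (1.1 equiv), MeOH (2 equiv), THF, 23 °C; then NaBO3·4H2O (5 equiv), THF/H2O 1:1, 23 °C
Reagents that add atoms: sodium perborate tetrahydrate, [Na+].[O-]OB=O.O.O.O.O
Why: Copper-catalysed enantioselective conjugate borylation, in which the chiral bisphosphine–Cu–Bpin species adds to one face of the (E)-enone to set C3 as the (R)-boronate 7 (methanol turns over the copper enolate, the unactivated (Z)-alkene is not borylated), followed by perborate oxidation that replaces C–B by C–O with retention to give the (R)-carbinol whose oxygen becomes O1 of the target.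

Step 3
Reactants: 8 (3R,15Z)-1-(2,5-dimethoxyphenyl)-3-hydroxyicos-15-en-1-one
Product: 10 (2R)-2-[(12Z)-heptadec-12-en-1-yl]-5,8-dihydroxychroman-4-one, via acylquinone 9 (not isolated)
Conditions: (NH4)2Ce(NO3)6 (2.2 equiv), MeCN/H2O 3:1, 0 °C, 10 min; extract into CH2Cl2, dry (MgSO4); then Sc(OTf)3 (5 mol%), CH2Cl2, 0 → 23 °C
Reagents that add atoms: water, O
Why: Proposed new method: (NH4)2Ce(NO3)6 oxidatively demethylates the hydroquinone dimethyl ether to acylquinone 9, whose C3 (the CH between the acyl-bearing carbon and the C4 carbonyl) is β to both the quinone C1 carbonyl and the side-chain ketone; Sc(OTf)3 chelation of that 1,3-dicarbonyl activates C3 and holds the tether over it, the secondary hydroxyl adds in a 6-endo oxa-Michael fashion, and enolisation re-aromatises the adduct to the hydroquinone, so the aryl C8a–O1 bond, ring B and both phenols form in one operation while the carbinol carbon keeps its (R) configuration because no bond to it is made or broken; the closest known reactions are the intermolecular C3-selective conjugate additions of amines, thiols, enols and arenes to 2-acyl-1,4-benzoquinones and the oxidative demethylation of 1,4-dimethoxyarenes to quinones.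

## Compound list

1 | 1-(2,5-dimethoxyphenyl)ethan-1-one (2',5'-dimethoxyacetophenone) | CC(=O)c1cc(OC)ccc1OC | starting material
2 | (13Z)-octadec-13-enal | CCCC/C=C\CCCCCCCCCCCC=O | starting material
3 | lithium 1-(2,5-dimethoxyphenyl)ethen-1-olate (lithium enolate of 1) | [Li+].[O-]C(=C)c1cc(OC)ccc1OC | intermediate
4 | lithium (15Z)-1-(2,5-dimethoxyphenyl)-1-oxoicos-15-en-3-olate (racemic lithium aldolate) | [Li+].[O-]C(CCCCCCCCCCC/C=C\CCCC)CC(=O)c1cc(OC)ccc1OC | intermediate
5 | (15Z)-1-(2,5-dimethoxyphenyl)-1-oxoicos-15-en-3-yl methanesulfonate (racemic) | CS(=O)(=O)OC(CCCCCCCCCCC/C=C\CCCC)CC(=O)c1cc(OC)ccc1OC | intermediate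
6 | (2E,15Z)-1-(2,5-dimethoxyphenyl)icosa-2,15-dien-1-one | CCCC/C=C\CCCCCCCCCCC/C=C/C(=O)c1cc(OC)ccc1OC | intermediate
7 | (3R,15Z)-1-(2,5-dimethoxyphenyl)-3-(4,4,5,5-tetramethyl-1,3,2-dioxaborolan-2-yl)icos-15-en-1-one | CCCC/C=C\CCCCCCCCCCC[C@@H](B1OC(C)(C)C(C)(C)O1)CC(=O)c1cc(OC)ccc1OC | intermediate
8 | (3R,15Z)-1-(2,5-dimethoxyphenyl)-3-hydroxyicos-15-en-1-one | CCCC/C=C\CCCCCCCCCCC[C@@H](O)CC(=O)c1cc(OC)ccc1OC | intermediate
9 | 2-[(3R,15Z)-3-hydroxyicos-15-enoyl]cyclohexa-2,5-diene-1,4-dione | CCCC/C=C\CCCCCCCCCCC[C@@H](O)CC(=O)C1=CC(=O)C=CC1=O | intermediate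
10 | (2R)-2-[(12Z)-heptadec-12-en-1-yl]-5,8-dihydroxychroman-4-one (CNP0081592.1) | CCCC/C=C\CCCCCCCCCCC[C@@H]1CC(=O)c2c(O)ccc(O)c2O1 | target

## Step count and risks

Total step count: 3. Longest linear sequence: 3 steps (1 or 2 → 6 → 8 → 10).

The three steps most likely to fail, most risky first:

**Step 3 (the proposed new step).** The ring closure on 9 may be slower than addition of water to 9, and cross-redox between product 10 and unreacted 9 can cap the yield. The fallback uses known chemistry, sets out from 2 and comes back at 10. Kabbe condensation of 2 with the known phenol 1-(2-hydroxy-3,6-dimethoxyphenyl)ethan-1-one F1 (pyrrolidine, EtOH, 80 °C; the only ortho phenol closes the ring) gives racemic 2-[(12Z)-heptadec-12-en-1-yl]-5,8-dimethoxychroman-4-one F2. BBr3 (CH2Cl2, –78 → 0 °C) cleaves both methyl ethers to racemic 2-[(12Z)-heptadec-12-en-1-yl]-5,8-dihydroxychroman-4-one F3. Preparative HPLC on a chiral stationary phase then gives 10, and the unwanted (2S)-2-[(12Z)-heptadec-12-en-1-yl]-5,8-dihydroxychroman-4-one F4 is re-equilibrated to F3 with DBU (retro-oxa-Michael/oxa-Michael) and recycled.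

**Step 2.** The enantiomeric excess, or the sense of induction, on this ortho-methoxyaryl β-alkyl enone may fall short. The fallback sets out from 6 and comes back at 8. Catalytic asymmetric nucleophilic epoxidation (La(OiPr)3/(R)-BINOL/Ph3As=O 1:1:1, 5 mol%, tBuOOH, 4 Å MS, THF, 23 °C) is expected to give the trans-epoxy ketone [(2S,3R)-3-[(12Z)-heptadec-12-en-1-yl]oxiran-2-yl](2,5-dimethoxyphenyl)methanone F5; the sense for (R)-BINOL is again from memory. SmI2 (THF/MeOH, –90 °C) then cleaves only the Cα–O bond and leaves the β-carbinol centre untouched, giving 8.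

**Step 1.** Retro-aldol of 4 on warming before mesylation, or incomplete elimination of 5, would lower the yield of 6. The fallback sets out from 1 and comes back at 6. CuBr2 (EtOAc/CHCl3, reflux) gives 2-bromo-1-(2,5-dimethoxyphenyl)ethan-1-one F6. PPh3 (toluene, 23 °C) gives [2-(2,5-dimethoxyphenyl)-2-oxoethyl]triphenylphosphonium bromide F7. Aqueous NaOH gives the stabilised ylide 1-(2,5-dimethoxyphenyl)-2-(triphenyl-λ5-phosphanylidene)ethan-1-one F8. Wittig olefination of F8 with 2 (toluene, 90 °C) gives 6 with high E selectivity and no base-sensitive aldol stage.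

## Further compounds

F1 | step 3 | 1-(2-hydroxy-3,6-dimethoxyphenyl)ethan-1-one (known phenol, used as such) | CC(=O)c1c(O)c(OC)ccc1OC
F2 | step 3 | racemic 2-[(12Z)-heptadec-12-en-1-yl]-5,8-dimethoxychroman-4-one | CCCC/C=C\CCCCCCCCCCCC1CC(=O)c2c(OC)ccc(OC)c2O1
F3 | step 3 | racemic 2-[(12Z)-heptadec-12-en-1-yl]-5,8-dihydroxychroman-4-one | CCCC/C=C\CCCCCCCCCCCC1CC(=O)c2c(O)ccc(O)c2O1
F4 | step 3 | (2S)-2-[(12Z)-heptadec-12-en-1-yl]-5,8-dihydroxychroman-4-one | CCCC/C=C\CCCCCCCCCCC[C@H]1CC(=O)c2c(O)ccc(O)c2O1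
F5 | step 2 | [(2S,3R)-3-[(12Z)-heptadec-12-en-1-yl]oxiran-2-yl](2,5-dimethoxyphenyl)methanone | CCCC/C=C\CCCCCCCCCCC[C@H]1O[C@@H]1C(=O)c1cc(OC)ccc1OC
F6 | step 1 | 2-bromo-1-(2,5-dimethoxyphenyl)ethan-1-one | BrCC(=O)c1cc(OC)ccc1OC
F7 | step 1 | [2-(2,5-dimethoxyphenyl)-2-oxoethyl]triphenylphosphonium bromide | [Br-].COc1ccc(OC)c(c1)C(=O)C[P+](c1ccccc1)(c1ccccc1)c1ccccc1
F8 | step 1 | 1-(2,5-dimethoxyphenyl)-2-(triphenyl-λ5-phosphanylidene)ethan-1-one | COc1ccc(OC)c(c1)C(=O)C=P(c1ccccc1)(c1ccccc1)c1ccccc1
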